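**Retrosynthetic overview**

1. Numbering: N4, C5–C8 (azepane CH2 groups), C9 (ring-fusion CH), C9a (aza-quaternary carbon), C1–C3 (pyrrolidine; C3 bears the side lactone C18–C21), cyclopentane C9a–C9–C10(Et)–C11(O)–C12, fused lactone O–C14(=O)–C13(Me)(OH)–C12. Last disconnection: the C8 methylene comes from a temporary C8 ketone (dithiolane, Raney Ni).
2. Key disconnection: N4–C5 and C9–C9a (with N4=C9a) are opened together. This unravels azepane, cyclopentane and pyrroline to an acyclic N-Boc γ-amino ketone that carries a cyclopropyl ketone (C8, with C5–C7 as the cyclopropane) and both lactones.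
3. Enabling feature: C9a is the α-amino carbon shared by the pyrrolidine and azepane rings and also a cyclopentane atom next to C9. With a C8 carbonyl, N4–C9a–C9–C8(=O) is a Mannich retron and C8(=O)–C7–C6–C5–N4 a homo-conjugate (cyclopropyl ketone) retron; C12 is α to C9a, so its configuration can be corrected in the same step.
4. The acyclic precursor is cut at C9a–C1 (Fukuyama coupling) into a thioester holding the fused lactone (C13 from (S)-citramalic acid, C11/C12 by Evans aldol, C10 by organo-photoredox alkylation) and an alkyl iodide holding the side lactone (C3 from L-homoserine, C18 by zinc allylation, C20 by hydrogenation).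
5. Ring order: fused lactone and side lactone first (separate fragments), then pyrroline, cyclopentane and azepane in one pot.

Key step: step 11

Assumption: the (2R,5S)-imidazolidinone used in step 1 is taken to shield the enamine face that leads to the (2R)-aldehyde; if the sense proves opposite, its enantiomer is used.

**Route**

Step 1
Reactants: 1 butanal; 2 2-bromo-1-cyclopropylethan-1-one
Product: 3 (2R)-4-cyclopropyl-2-ethyl-4-oxobutanal
Conditions: (2R,5S)-2-tert-butyl-3,5-dimethylimidazolidin-4-one·TfOH (20 mol%), Ru(bpy)3Cl2 (0.5 mol%), 2,6-lutidine, DMF, visible light, 23 °C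
Reagents that add atoms: none
Why: Enamine organocatalysis merged with photoredox catalysis (enantioselective α-alkylation of aldehydes with α-bromo ketones): the α-keto radical from 2 adds to the enamine face left open by the tert-butyl group, which sets C10 (R), and the cyclopropane, not being on the radical carbon, stays closed.

Step 2
Reactants: 4 (2S)-2-hydroxy-2-methylbutanedioic acid ((S)-citramalic acid)
Product: 5 2-[(4S)-2,2,4-trimethyl-5-oxo-1,3-dioxolan-4-yl]acetic acid
Conditions: 2,2-dimethoxypropane, TsOH·H2O (cat.), rt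
Reagents that add atoms: 2,2-dimethoxypropane, COC(C)(C)OC
Why: Acid-catalysed dioxolanone (acetonide) formation ties up the tertiary α-hydroxy acid as the five-membered ring and leaves the CH2CO2H arm free; C13 is not touched.

Step 3
Reactants: 5 2-[(4S)-2,2,4-trimethyl-5-oxo-1,3-dioxolan-4-yl]acetic acid; 6 (4R)-4-benzyl-1,3-oxazolidin-2-one
Product: 7 (4R)-4-benzyl-3-{2-[(4S)-2,2,4-trimethyl-5-oxo-1,3-dioxolan-4-yl]acetyl}-1,3-oxazolidin-2-one
Conditions: DCC, DMAP (cat.), CH2Cl2, 0 °C to rt
Reagents that add atoms: none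
Why: Carbodiimide-mediated N-acylation of the oxazolidinone with the free acid installs the auxiliary; no stereocentre is involved.

Step 4
Reactants: 7 (4R)-4-benzyl-3-{2-[(4S)-2,2,4-trimethyl-5-oxo-1,3-dioxolan-4-yl]acetyl}-1,3-oxazolidin-2-one; 3 (2R)-4-cyclopropyl-2-ethyl-4-oxobutanal
Product: 10 (4R)-4-benzyl-3-[(2S,3S,4S)-2-[(3R)-1-cyclopropyl-1-oxopentan-3-yl]-4-hydroxy-4-methyl-5-oxooxolane-3-carbonyl]-1,3-oxazolidin-2-one, via boron enolate 8 (not isolated), via aldol adduct 9 (not isolated)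
Conditions: Bu2BOTf, i-Pr2NEt, CH2Cl2, −78 to 0 °C; then 3, −78 to 0 °C; pH 7 buffer, MeOH, H2O2; then TsOH·H2O (cat.), CH2Cl2, rt
Reagents that add atoms: none
Why: Evans syn-aldol: the Z-boron enolate reacts through a Zimmerman–Traxler chair on the face away from the benzyl group, which sets C11 (S) and C12 under auxiliary control (overriding the weak Felkin bias of 3), and the new C11 hydroxyl then opens the dioxolanone (5-exo-trig transacylation, loss of acetone) to the γ-lactone with the C12 acyl group trans to the C10 chain.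

Step 5
Reactants: 10 (4R)-4-benzyl-3-[(2S,3S,4S)-2-[(3R)-1-cyclopropyl-1-oxopentan-3-yl]-4-hydroxy-4-methyl-5-oxooxolane-3-carbonyl]-1,3-oxazolidin-2-one
Product: 11 S-ethyl (2S,3S,4S)-2-[(3R)-1-cyclopropyl-1-oxopentan-3-yl]-4-hydroxy-4-methyl-5-oxooxolane-3-carbothioate
Conditions: EtSH, n-BuLi, THF, −78 to 0 °C; aq. NH4Cl
Reagents that add atoms: ethanethiol, CCS
Why: Lithium ethanethiolate attacks the exocyclic imide carbonyl selectively (transthioesterification of N-acyl oxazolidinones) and frees the auxiliary, and the weakly basic thiolate at low temperature should leave C12 and the β-acyloxy lactone intact.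

Step 6
Reactants: 12 tert-butyl N-[(3S)-2-oxooxolan-3-yl]carbamate (N-Boc-L-homoserine lactone)
Product: 13 tert-butyl N-[(3S)-2-hydroxyoxolan-3-yl]carbamate (lactol, both anomers)
Conditions: i-Bu2AlH, CH2Cl2, −78 °C; aq. potassium sodium tartrate
Reagents that add atoms: none
Why: Half-reduction of a γ-lactone stops at the lactol because the tetrahedral aluminate is stable at −78 °C; C3 is not deprotonated under these conditions.

Step 7
Reactants: 13 tert-butyl N-[(3S)-2-hydroxyoxolan-3-yl]carbamate; 14 ethyl 2-(bromomethyl)prop-2-enoate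
Product: 16 tert-butyl N-[(1S)-3-hydroxy-1-[(2S)-4-methylidene-5-oxooxolan-2-yl]propyl]carbamate, via hydroxy ester 15 (not isolated)
Conditions: Zn dust, THF/sat. aq. NH4Cl, rt; then TsOH·H2O (cat.), CH2Cl2, rt
Reagents that add atoms: none
Why: Barbier-type allylation of the open hydroxy aldehyde form of 13 with the 2-(ethoxycarbonyl)allylzinc reagent (Dreiding–Schmidt α-methylene lactone synthesis); Cram-chelate addition (zinc bridging carbamate and aldehyde) should favour the syn amino alcohol, C18 (S), and acid then closes the lactone.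

Step 8
Reactants: 16 tert-butyl N-[(1S)-3-hydroxy-1-[(2S)-4-methylidene-5-oxooxolan-2-yl]propyl]carbamate
Product: 17 tert-butyl N-[(1S)-3-hydroxy-1-[(2S,4S)-4-methyl-5-oxooxolan-2-yl]propyl]carbamate
Conditions: H2 (1 atm), Pd/C, EtOAc, rt
Reagents that add atoms: none
Why: Heterogeneous hydrogenation delivers H2 to the exocyclic methylene from the face opposite the C18 substituent, so the methyl group ends cis to it, C20 (S).

Step 9
Reactants: 17 tert-butyl N-[(1S)-3-hydroxy-1-[(2S,4S)-4-methyl-5-oxooxolan-2-yl]propyl]carbamate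
Product: 18 tert-butyl N-[(1S)-3-iodo-1-[(2S,4S)-4-methyl-5-oxooxolan-2-yl]propyl]carbamate
Conditions: I2, PPh3, imidazole, CH2Cl2, 0 °C to rt
Reagents that add atoms: iodine, II
Why: Appel-type iodination of the primary alcohol (SN2 at CH2); carbamate N–H and lactone are inert at this temperature.

Step 10
Reactants: 18 tert-butyl N-[(1S)-3-iodo-1-[(2S,4S)-4-methyl-5-oxooxolan-2-yl]propyl]carbamate; 11 S-ethyl (2S,3S,4S)-2-[(3R)-1-cyclopropyl-1-oxopentan-3-yl]-4-hydroxy-4-methyl-5-oxooxolane-3-carbothioate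
Product: 20 tert-butyl N-[(1S)-4-[(2S,3S,4S)-2-[(3R)-1-cyclopropyl-1-oxopentan-3-yl]-4-hydroxy-4-methyl-5-oxooxolan-3-yl]-1-[(2S,4S)-4-methyl-5-oxooxolan-2-yl]-4-oxobutyl]carbamate, via alkylzinc iodide 19 (not isolated)
Conditions: Zn dust (activated with Me3SiCl), DMF, rt; then 11, PdCl2(PPh3)2 (5 mol%), PhMe, rt
Reagents that add atoms: none
Why: Fukuyama coupling: zinc inserts into the primary C–I bond (carbamate and lactone tolerated) and the alkylzinc iodide (used in excess) is acylated by the thioester after its oxidative addition to zerovalent palladium, which forms C9a–C1 without touching ketone, lactones or the tertiary alcohol and without involving a stereocentre.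

Step 11
Reactants: 20 tert-butyl N-[(1S)-4-[(2S,3S,4S)-2-[(3R)-1-cyclopropyl-1-oxopentan-3-yl]-4-hydroxy-4-methyl-5-oxooxolan-3-yl]-1-[(2S,4S)-4-methyl-5-oxooxolan-2-yl]-4-oxobutyl]carbamate
Product: 24 pentacyclic amino ketone (8-oxo derivative of the target; configured as the target at every centre), via cyclic imine 21 (not isolated), via spiro amino ketone 22 (not isolated), via bromo ketone 23 (not isolated)
Conditions: TFA, CH2Cl2, 0 to 40 °C; then HBr (33% in AcOH), rt; evaporate; K2CO3, MeCN, 50 °C (one pot)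
Reagents that add atoms: none
Why: TFA removes Boc and the γ-amino ketone condenses (5-exo-trig addition, loss of water) to the pyrrolinium ion of 21 (N4=C9a); C12, now α to the iminium, equilibrates through the enamine, and only the epimer with C9a cis to the C10 chain on the lactone can close the next ring at a useful rate, so the trans material from step 4 is funnelled into one series (Curtin–Hammett). The cyclopropyl ketone can enolise only toward C9, and this enol attacks C9a in an intramolecular Mannich reaction, 5-(enolexo)-exo-trig, which closes the cyclopentane cis-fused to the lactone (22); the closest known reaction type is the acid-mediated intramolecular Mannich cyclisation of cyclic ketiminium ions on tethered ketones that is used to make α-tertiary amines. C9a is set by attack on the pyrrolinium face anti to the C3 lactone substituent, which leaves N4 on the convex face trans to C13. C9 is set by allylic 1,3-strain in the enol (H–C10 in the enol plane), so C8 ends trans to the ethyl group, the arrangement that is also expected to be favoured while C9 can still equilibrate next to the ketone. HBr then opens the protonated cyclopropyl ketone at a methylene carbon (homo-conjugate addition) to bromo ketone 23, and after basification N4 displaces bromide, 7-exo-tet, to close the trans-fused azepane (N4–C5). The step needs Mannich closure through C9 and not C7 (secured by the cyclopropane, whose methine cannot enolise) and N-alkylation in preference to aminolysis of either lactone (secured by the primary bromide and by the trans disposition of N4 and C14).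

Step 12
Reactants: 24 pentacyclic amino ketone (8-oxo derivative of the target)
Product: 25 8,8-(ethane-1,2-diyldisulfanediyl) derivative of the target (spiro-1,3-dithiolane at C8)
Conditions: HSCH2CH2SH, BF3·OEt2, CH2Cl2, 0 °C to rt
Reagents that add atoms: ethane-1,2-dithiol, SCCS
Why: Lewis acid-promoted dithioketalisation of the C8 ketone; the complexed amine cannot trigger retro-Mannich cleavage, and lactones and the tertiary alcohol are inert.

Step 13
Reactants: 25 spiro-1,3-dithiolane at C8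
Product: 26 target CNP0260919.2, (3S,9R,9aS,10R,11S,12R,13S,18S,20S)-configured
Conditions: Raney Ni (washed neutral), EtOH/THF, 50 °C
Reagents that add atoms: none
Why: Mozingo reduction: Raney Ni hydrogenolyses both C–S bonds and turns C8 into CH2, while lactones, tertiary amine, tertiary alcohol and all stereocentres are left alone.

**Compound list**

1 | butanal | CCCC=O | starting material
2 | 2-bromo-1-cyclopropylethan-1-one | BrCC(=O)C1CC1 | starting material
3 | (2R)-4-cyclopropyl-2-ethyl-4-oxobutanal | CC[C@H](CC(=O)C1CC1)C=O | intermediate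
4 | (2S)-2-hydroxy-2-methylbutanedioic acid ((S)-citramalic acid) | OC(=O)[C@@](C)(O)CC(=O)O | starting material
5 | 2-[(4S)-2,2,4-trimethyl-5-oxo-1,3-dioxolan-4-yl]acetic acid | O=C1OC(C)(C)O[C@@]1(C)CC(=O)O | intermediate
6 | (4R)-4-benzyl-1,3-oxazolidin-2-one | O=C1N[C@H](Cc2ccccc2)CO1 | starting material
7 | (4R)-4-benzyl-3-{2-[(4S)-2,2,4-trimethyl-5-oxo-1,3-dioxolan-4-yl]acetyl}-1,3-oxazolidin-2-one | O=C1OC(C)(C)O[C@@]1(C)CC(=O)N1[C@H](Cc2ccccc2)COC1=O | intermediate
8 | dibutylboron (Z)-enolate of 7 | CCCCB(CCCC)O/C(N1[C@H](Cc2ccccc2)COC1=O)=C\[C@]1(C)OC(C)(C)OC1=O | intermediate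
9 | (4R)-4-benzyl-3-[(2S,3S,4R)-6-cyclopropyl-4-ethyl-3-hydroxy-6-oxo-2-[(4S)-2,2,4-trimethyl-5-oxo-1,3-dioxolan-4-yl]hexanoyl]-1,3-oxazolidin-2-one (aldol adduct) | CC[C@H](CC(=O)C1CC1)[C@H](O)[C@H](C(=O)N1[C@H](Cc2ccccc2)COC1=O)[C@]1(C)OC(C)(C)OC1=O | intermediate
10 | (4R)-4-benzyl-3-[(2S,3S,4S)-2-[(3R)-1-cyclopropyl-1-oxopentan-3-yl]-4-hydroxy-4-methyl-5-oxooxolane-3-carbonyl]-1,3-oxazolidin-2-one | CC[C@H](CC(=O)C1CC1)[C@@H]1OC(=O)[C@@](C)(O)[C@H]1C(=O)N1[C@H](Cc2ccccc2)COC1=O | intermediate
11 | S-ethyl (2S,3S,4S)-2-[(3R)-1-cyclopropyl-1-oxopentan-3-yl]-4-hydroxy-4-methyl-5-oxooxolane-3-carbothioate | CC[C@H](CC(=O)C1CC1)[C@@H]1OC(=O)[C@@](C)(O)[C@H]1C(=O)SCC | intermediate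
12 | tert-butyl N-[(3S)-2-oxooxolan-3-yl]carbamate (N-Boc-L-homoserine lactone) | O=C1OCC[C@@H]1NC(=O)OC(C)(C)C | starting material
13 | tert-butyl N-[(3S)-2-hydroxyoxolan-3-yl]carbamate (lactol) | OC1OCC[C@@H]1NC(=O)OC(C)(C)C | intermediate
14 | ethyl 2-(bromomethyl)prop-2-enoate | CCOC(=O)C(=C)CBr | starting material
15 | ethyl (4S,5S)-5-[(tert-butoxycarbonyl)amino]-4,7-dihydroxy-2-methylideneheptanoate | OCC[C@@H]([C@@H](O)CC(=C)C(=O)OCC)NC(=O)OC(C)(C)C | intermediate
16 | tert-butyl N-[(1S)-3-hydroxy-1-[(2S)-4-methylidene-5-oxooxolan-2-yl]propyl]carbamate | OCC[C@@H]([C@@H]1CC(=C)C(=O)O1)NC(=O)OC(C)(C)C | intermediate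
17 | tert-butyl N-[(1S)-3-hydroxy-1-[(2S,4S)-4-methyl-5-oxooxolan-2-yl]propyl]carbamate | OCC[C@@H]([C@@H]1C[C@H](C)C(=O)O1)NC(=O)OC(C)(C)C | intermediate
18 | tert-butyl N-[(1S)-3-iodo-1-[(2S,4S)-4-methyl-5-oxooxolan-2-yl]propyl]carbamate | ICC[C@@H]([C@@H]1C[C@H](C)C(=O)O1)NC(=O)OC(C)(C)C | intermediate
19 | [(3S)-3-[(tert-butoxycarbonyl)amino]-3-[(2S,4S)-4-methyl-5-oxooxolan-2-yl]propyl](iodo)zinc | I[Zn]CC[C@@H]([C@@H]1C[C@H](C)C(=O)O1)NC(=O)OC(C)(C)C | intermediate
20 | tert-butyl N-[(1S)-4-[(2S,3S,4S)-2-[(3R)-1-cyclopropyl-1-oxopentan-3-yl]-4-hydroxy-4-methyl-5-oxooxolan-3-yl]-1-[(2S,4S)-4-methyl-5-oxooxolan-2-yl]-4-oxobutyl]carbamate | CC[C@H](CC(=O)C1CC1)[C@@H]1OC(=O)[C@@](C)(O)[C@H]1C(=O)CC[C@@H]([C@@H]1C[C@H](C)C(=O)O1)NC(=O)OC(C)(C)C | intermediate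
21 | (3S,4S,5S)-5-[(3R)-1-cyclopropyl-1-oxopentan-3-yl]-3-hydroxy-3-methyl-4-[(2S)-2-[(2S,4S)-4-methyl-5-oxooxolan-2-yl]-3,4-dihydro-2H-pyrrol-5-yl]oxolan-2-one (cyclic imine, C12 still trans) | CC[C@H](CC(=O)C1CC1)[C@@H]1OC(=O)[C@@](C)(O)[C@H]1C1=N[C@@H](CC1)[C@@H]1C[C@H](C)C(=O)O1 | intermediate
22 | spiro amino ketone: pyrrolidine (N4, C1–C3, C9a) spiro at C9a to the cyclopentane C9a–C9–C10–C11–C12, lactone cis-fused at C11–C12, cyclopropylcarbonyl on C9, N4–H; configured as the target | CC[C@H]1[C@@H]2OC(=O)[C@@](C)(O)[C@@H]2[C@]2(CC[C@@H]([C@@H]3C[C@H](C)C(=O)O3)N2)[C@@H]1C(=O)C1CC1 | intermediate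
23 | bromo ketone: as 22 but 4-bromobutanoyl on C9 | CC[C@H]1[C@@H]2OC(=O)[C@@](C)(O)[C@@H]2[C@]2(CC[C@@H]([C@@H]3C[C@H](C)C(=O)O3)N2)[C@@H]1C(=O)CCCBr | intermediate
24 | pentacyclic amino ketone (8-oxo derivative of the target) | CC[C@H]1[C@@H]2OC(=O)[C@@](C)(O)[C@@H]2[C@@]23CC[C@@H]([C@@H]4C[C@H](C)C(=O)O4)N2CCCC(=O)[C@H]13 | intermediate
25 | spiro-1,3-dithiolane at C8 of the target skeleton | CC[C@H]1[C@@H]2OC(=O)[C@@](C)(O)[C@@H]2[C@@]23CC[C@@H]([C@@H]4C[C@H](C)C(=O)O4)N2CCCC4(SCCS4)[C@H]13 | intermediate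
26 | target CNP0260919.2, (3S,9R,9aS,10R,11S,12R,13S,18S,20S) | CC[C@H]1[C@@H]2OC(=O)[C@@](C)(O)[C@@H]2[C@@]23CC[C@@H]([C@@H]4C[C@H](C)C(=O)O4)N2CCCC[C@H]13 | target

**Step count and risks**

Total steps: 13. Longest linear sequence: 8 steps (steps 2, 3, 4, 5, 10, 11, 12, 13, or equally steps 6 to 13).

Most likely to fail, step 11: the Mannich closure may be outrun by opening of the fused lactone (β-elimination through the C12 enamine) or by retro-aldol loss of the C13 unit through the iminium. Facial selectivity at C9a may be poor, and C9 may epimerise before or after the azepane closes. Fallback, from 20 back to 22: pyrrolidine and AcOH in PhMe at 80 °C should bring about intramolecular aldol condensation of the 1,6-diketone (C9 onto the C9a carbonyl, with C12 correcting through the enol) to the 1-acylcyclopentene, N-Boc amino enone F1. TFA in CH2Cl2 then removes the Boc group and, after neutralisation (NaHCO3, MeOH), the amine should add to C9a in a 5-exo-trig aza-Michael reaction anti to the C3 substituent, with C9 set by protonation cis to ethyl. This gives 22 as an isolated compound, which HBr in AcOH and then K2CO3 in MeCN, run as separate operations, take through 23 to 24.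

Second, step 4: enolisation and addition of the neopentyl-type boron enolate may be slow, or the enolate may undergo β-elimination with opening of the dioxolanone. Fallback, from 6 and 3 back to 11, builds the lactone first and adds the C13 substituents afterwards.
- Acylation of 6 (n-BuLi, methyl 4-chloro-4-oxobutanoate, THF, −78 °C) gives (4R)-4-benzyl-3-(4-methoxy-4-oxobutanoyl)-1,3-oxazolidin-2-one F2.
- The Bu2BOTf/i-Pr2NEt aldol with 3, then acid-catalysed lactonisation, gives the trans paraconic imide F3.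
- LiOH/H2O2 frees the paraconic acid F4.
- Its dianion (NaN(SiMe3)2, THF, −78 °C) is hydroxylated by 3-phenyl-2-(phenylsulfonyl)oxaziridine anti to the carboxylate, giving hydroxy acid F5.
- The trianion (LiN(i-Pr)2, then MeI) is methylated, again anti to the carboxylate, so the hydroxyl is pushed to the face needed for C13 (S), giving hydroxy methyl acid F6.
- EtSH, DCC and DMAP convert F6 into 11.

Third, step 7: facial selectivity at C18 may be poor (chelate against Felkin addition). Fallback, from 12 back to 17, sets C18 by reagent control.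
- Me(MeO)NH·HCl/AlMe3 opens the lactone and t-BuMe2SiCl/imidazole caps the primary alcohol, giving Weinreb amide F7.
- Vinylmagnesium bromide gives enone F8.
- Reduction with BH3·SMe2 and the 2-methyl-CBS-oxazaborolidine enantiomer that delivers the (3S)-alcohol gives allylic alcohol F9.
- Methacryloyl chloride, Et3N and DMAP give methacrylate F10.
- Ring-closing metathesis with the second-generation Grubbs catalyst (CH2Cl2, 40 °C) gives butenolide F11.
- H2 over Pd/C adds anti to the C18 substituent and gives the cis lactone silyl ether F12.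
- HF·pyridine frees 17.

Further compounds
F1 | step 11 | N-Boc amino enone: lactone cis-fused to a cyclopentene with C9=C9a, cyclopropylcarbonyl on C9, CH2CH2CH(NHBoc)(side lactone) chain on C9a | CC[C@H]1[C@@H]2OC(=O)[C@@](C)(O)[C@@H]2C(CC[C@@H]([C@@H]3C[C@H](C)C(=O)O3)NC(=O)OC(C)(C)C)=C1C(=O)C1CC1
F2 | step 4 | (4R)-4-benzyl-3-(4-methoxy-4-oxobutanoyl)-1,3-oxazolidin-2-one | COC(=O)CCC(=O)N1[C@H](Cc2ccccc2)COC1=O
F3 | step 4 | (4R)-4-benzyl-3-[(2S,3R)-2-[(3R)-1-cyclopropyl-1-oxopentan-3-yl]-5-oxooxolane-3-carbonyl]-1,3-oxazolidin-2-one | CC[C@H](CC(=O)C1CC1)[C@@H]1OC(=O)C[C@H]1C(=O)N1[C@H](Cc2ccccc2)COC1=O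
F4 | step 4 | (2S,3R)-2-[(3R)-1-cyclopropyl-1-oxopentan-3-yl]-5-oxooxolane-3-carboxylic acid | CC[C@H](CC(=O)C1CC1)[C@@H]1OC(=O)C[C@H]1C(=O)O
F5 | step 4 | (2S,3R,4R)-2-[(3R)-1-cyclopropyl-1-oxopentan-3-yl]-4-hydroxy-5-oxooxolane-3-carboxylic acid | CC[C@H](CC(=O)C1CC1)[C@@H]1OC(=O)[C@H](O)[C@H]1C(=O)O
F6 | step 4 | (2S,3S,4S)-2-[(3R)-1-cyclopropyl-1-oxopentan-3-yl]-4-hydroxy-4-methyl-5-oxooxolane-3-carboxylic acid | CC[C@H](CC(=O)C1CC1)[C@@H]1OC(=O)[C@@](C)(O)[C@H]1C(=O)O
F7 | step 7 | tert-butyl N-[(2S)-4-[(tert-butyldimethylsilyl)oxy]-1-[methoxy(methyl)amino]-1-oxobutan-2-yl]carbamate | CON(C)C(=O)[C@H](CCO[Si](C)(C)C(C)(C)C)NC(=O)OC(C)(C)C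
F8 | step 7 | tert-butyl N-[(4S)-6-[(tert-butyldimethylsilyl)oxy]-3-oxohex-1-en-4-yl]carbamate | C=CC(=O)[C@H](CCO[Si](C)(C)C(C)(C)C)NC(=O)OC(C)(C)C
F9 | step 7 | tert-butyl N-[(3S,4S)-6-[(tert-butyldimethylsilyl)oxy]-3-hydroxyhex-1-en-4-yl]carbamate | C=C[C@H](O)[C@H](CCO[Si](C)(C)C(C)(C)C)NC(=O)OC(C)(C)C
F10 | step 7 | (3S,4S)-4-[(tert-butoxycarbonyl)amino]-6-[(tert-butyldimethylsilyl)oxy]hex-1-en-3-yl 2-methylprop-2-enoate | C=C[C@H](OC(=O)C(C)=C)[C@H](CCO[Si](C)(C)C(C)(C)C)NC(=O)OC(C)(C)C
F11 | step 7 | tert-butyl N-[(1S)-3-[(tert-butyldimethylsilyl)oxy]-1-[(2S)-4-methyl-5-oxo-2,5-dihydrofuran-2-yl]propyl]carbamate | CC1=C[C@@H]([C@H](CCO[Si](C)(C)C(C)(C)C)NC(=O)OC(C)(C)C)OC1=O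
F12 | step 7 | tert-butyl N-[(1S)-3-[(tert-butyldimethylsilyl)oxy]-1-[(2S,4S)-4-methyl-5-oxooxolan-2-yl]propyl]carbamate | C[C@H]1C[C@@H]([C@H](CCO[Si](C)(C)C(C)(C)C)NC(=O)OC(C)(C)C)OC1=O
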